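**Strategy.** Ring A of the coumarin is made last. Its oxygens on C5, C7 and C8a sit in a 1,3,5 (acetate-type) relationship, so the C5–C6 bond can be cut back to a methyl ketone and an ester. The precursor is a 4-aryl-2-pyranone that carries a methyl ester on the future C4a and a 1-methoxy-2-oxopropyl chain on the future C8a. Twofold deprotonation lets the terminal methyl carbon acylate itself on the ester. This single operation forms C5–C6, closes ring A and, by enolisation, delivers the 5,7-dihydroxy-8-methoxycoumarin with every oxygen in place. Two O-methylations and debenzylation finish the synthesis.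

Key step: step 5

Remark: the alkynoate is made as its methyl ester, so that methoxide released on lactonisation in step 3 cannot scramble the C5 methyl ester of the precursor.
Remark: pyranone positions are numbered with the lactone carbonyl as C2 (aryl on C4, ester on C5, side chain on C6). Compounds 6, 10 and 11 are racemic (10 is also a diastereomer mixture). These centres vanish on aromatisation and the target is achiral.
Assumption: 2,3,5-trimethoxyphenol, needed only in the fallback for step 5, is taken to be purchasable.

**Step 1**
Reactants: 1 3-(benzyloxy)-4-methoxybenzaldehyde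
Product: 2 2-(benzyloxy)-4-(2,2-dibromoethenyl)-1-methoxybenzene
Conditions: CBr4, PPh3, CH2Cl2, 0 °C
Reagents that add atoms: carbon tetrabromide, BrC(Br)(Br)Br
Why: Ramirez dibromo-olefination (first half of the Corey–Fuchs sequence), in which the ylide formed from CBr4 and PPh3 should undergo a Wittig reaction with the aromatic aldehyde while both ethers stay inert.

**Step 2**
Reactants: 2 2-(benzyloxy)-4-(2,2-dibromoethenyl)-1-methoxybenzene
Product: 4 methyl 3-[3-(benzyloxy)-4-methoxyphenyl]prop-2-ynoate, via lithium acetylide 3 (not isolated)
Conditions: n-BuLi (2.1 equiv), THF, −78 °C; then ClCO2Me, −78 → 0 °C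
Reagents that add atoms: methyl chloroformate, COC(=O)Cl
Why: Second half of the Corey–Fuchs sequence, in which bromine–lithium exchange and Fritsch–Buttenberg–Wiechell rearrangement should give the lithium acetylide, which is C-acylated by the chloroformate to the ynoate.

**Step 3**
Reactants: 4 methyl 3-[3-(benzyloxy)-4-methoxyphenyl]prop-2-ynoate; 5 methyl 4-methoxy-3-oxobutanoate
Product: 7 methyl 4-[3-(benzyloxy)-4-methoxyphenyl]-6-(methoxymethyl)-2-oxo-2H-pyran-5-carboxylate, via Michael adduct 6 (not isolated)
Conditions: Cs2CO3 (0.3 equiv), DMF, rt → 60 °C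
Reagents that add atoms: none
Why: Base-catalysed Michael addition of the doubly activated carbon of the β-keto ester to the β-carbon of the ynoate, followed by lactonisation of the ketone enol oxygen onto the acrylate ester (the classical 2-pyranone annulation of a 1,3-dicarbonyl compound with an alkynoate), should place the aryl group on C4, the ester on C5 and the methoxymethyl group on C6.

**Step 4**
Reactants: 7 methyl 4-[3-(benzyloxy)-4-methoxyphenyl]-6-(methoxymethyl)-2-oxo-2H-pyran-5-carboxylate; 8 N-methoxy-N-methylacetamide
Product: 11 methyl 4-[3-(benzyloxy)-4-methoxyphenyl]-6-(1-methoxy-2-oxopropyl)-2-oxo-2H-pyran-5-carboxylate (racemic), via lithiated pyranone 9 (not isolated), via tetrahedral adduct 10 (not isolated)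
Conditions: LiN(SiMe3)2 (1.2 equiv), THF, −78 °C; then 8, −78 → −30 °C; 1 M HCl
Reagents that add atoms: none
Why: Vinylogous enolate C-acylation with a Weinreb amide, in which the methylene of the 6-methoxymethyl group (acidified through the ring by the C5 ester and the lactone carbonyl) should be lithiated and react at the exocyclic carbon as 6-alkyl-2-pyranone anions do, the chelated tetrahedral adduct preventing over-acylation; the new stereocentre forms without control and is erased in step 5.

**Step 5**
Reactants: 11 methyl 4-[3-(benzyloxy)-4-methoxyphenyl]-6-(1-methoxy-2-oxopropyl)-2-oxo-2H-pyran-5-carboxylate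
Product: 14 4-[3-(benzyloxy)-4-methoxyphenyl]-5,7-dihydroxy-8-methoxy-2H-chromen-2-one, via dilithium dianion 12 (not isolated), via ring-closed enolate 13 (not isolated)
Conditions: LiN(i-Pr)2 (3 equiv), THF, −78 → 0 °C; 1 M HCl
Reagents that add atoms: none
Why: Proposed new method: the first equivalent of amide base removes the hydrogen on the methoxy-bearing carbon (flanked by the ketone and the vinylogous ester and lactone), the second removes a hydrogen of the terminal methyl group, and the much more basic terminal enolate carbon then adds to the neighbouring C5 ester carbonyl and expels methoxide, which forges C5–C6 of the coumarin. The closest known reactions are the Claisen (Dieckmann-type) cyclisations of β-dicarbonyl dianions and of o-acetonylbenzoates to resorcinols and naphthalene-1,3-diols; a 2-pyranone has not served as the tether in such a closure. Ring A closes in a 6-exo-trig (enolendo) mode, the nucleophilic chain and the ester being held cis on the pyranone C5=C6 bond (future C4a=C8a). No stereocentre is created: the racemic centre of 11 becomes sp2 C8, and the ring-closed enolate 13 should tautomerise at once to the aromatic 5,7-diol, which makes the closure irreversible. The step needs C-acylation by the terminal carbon to win over O-acylation by the inner enolate oxygen and over attack on the lactone; the higher nucleophilicity of the kinetically formed terminal carbanion, a hindered non-nucleophilic base, low temperature and the deactivation of the pyranone as part of the delocalised monoanion should secure this. The oxygen pattern cannot vary, since O1 comes from the pyranone, the 8-methoxy group from the methoxyacetoacetate, and the 5- and 7-oxygens from the ester and ketone carbonyls.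

**Step 6**
Reactants: 14 4-[3-(benzyloxy)-4-methoxyphenyl]-5,7-dihydroxy-8-methoxy-2H-chromen-2-one
Product: 15 4-[3-(benzyloxy)-4-methoxyphenyl]-5,7,8-trimethoxy-2H-chromen-2-one
Conditions: Me2SO4 (3 equiv), K2CO3, acetone, reflux
Reagents that add atoms: dimethyl sulfate, COS(=O)(=O)OC
Why: Williamson-type O-methylation of both phenols with a hard methylating agent and a mild carbonate base, under which the lactone and the benzyl ether should remain untouched.

**Step 7**
Reactants: 15 4-[3-(benzyloxy)-4-methoxyphenyl]-5,7,8-trimethoxy-2H-chromen-2-one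
Product: 16 4-(3-hydroxy-4-methoxyphenyl)-5,7,8-trimethoxy-2H-chromen-2-one (3'-hydroxy-5,7,8,4'-tetramethoxy-4-phenylcoumarin)
Conditions: H2 (1 atm), Pd/C (10 wt % Pd), EtOAc/MeOH, rt
Reagents that add atoms: none
Why: Catalytic hydrogenolysis of the benzyl aryl ether, which should be much faster than reduction of the trisubstituted, aryl-conjugated C3=C4 bond of the coumarin, so the reaction is stopped once debenzylation is complete.

**Compound list**
1 | 3-(benzyloxy)-4-methoxybenzaldehyde | COc1ccc(C=O)cc1OCc1ccccc1 | starting material
2 | 2-(benzyloxy)-4-(2,2-dibromoethenyl)-1-methoxybenzene | COc1ccc(C=C(Br)Br)cc1OCc1ccccc1 | intermediate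
3 | lithium [3-(benzyloxy)-4-methoxyphenyl]acetylide | [Li+].[C-]#Cc1ccc(OC)c(OCc2ccccc2)c1 | intermediate (not isolated)
4 | methyl 3-[3-(benzyloxy)-4-methoxyphenyl]prop-2-ynoate | COC(=O)C#Cc1ccc(OC)c(OCc2ccccc2)c1 | intermediate
5 | methyl 4-methoxy-3-oxobutanoate | COCC(=O)CC(=O)OC | starting material
6 | dimethyl (E)-3-[3-(benzyloxy)-4-methoxyphenyl]-4-(methoxyacetyl)pent-2-enedioate (racemic Michael adduct) | COC(=O)/C=C(/c1ccc(OC)c(OCc2ccccc2)c1)C(C(=O)COC)C(=O)OC | intermediate (not isolated)
7 | methyl 4-[3-(benzyloxy)-4-methoxyphenyl]-6-(methoxymethyl)-2-oxo-2H-pyran-5-carboxylate | COCc1oc(=O)cc(-c2ccc(OC)c(OCc3ccccc3)c2)c1C(=O)OC | intermediate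
8 | N-methoxy-N-methylacetamide | CC(=O)N(C)OC | starting material
9 | lithium salt of 7 deprotonated at the methoxymethyl carbon (lithiated pyranone) | [Li+].CO[CH-]c1oc(=O)cc(-c2ccc(OC)c(OCc3ccccc3)c2)c1C(=O)OC | intermediate (not isolated)
10 | lithium alkoxide adduct of 9 and 8 (tetrahedral adduct, diastereomer mixture, racemic) | [Li+].COC(c1oc(=O)cc(-c2ccc(OC)c(OCc3ccccc3)c2)c1C(=O)OC)C(C)([O-])N(C)OC | intermediate (not isolated)
11 | methyl 4-[3-(benzyloxy)-4-methoxyphenyl]-6-(1-methoxy-2-oxopropyl)-2-oxo-2H-pyran-5-carboxylate (racemic) | COC(C(C)=O)c1oc(=O)cc(-c2ccc(OC)c(OCc3ccccc3)c2)c1C(=O)OC | intermediate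
12 | dilithium dianion of 11 (deprotonated at the methoxy-bearing carbon and at the terminal methyl) | [Li+].[Li+].[CH2-]C(=O)[C-](OC)c1oc(=O)cc(-c2ccc(OC)c(OCc3ccccc3)c2)c1C(=O)OC | intermediate (not isolated)
13 | lithium 4-[3-(benzyloxy)-4-methoxyphenyl]-8-methoxy-2,5-dioxo-5,6-dihydro-2H-chromen-7-olate (ring-closed enolate) | [Li+].COC1=C([O-])CC(=O)c2c1oc(=O)cc2-c1ccc(OC)c(OCc3ccccc3)c1 | intermediate (not isolated)
14 | 4-[3-(benzyloxy)-4-methoxyphenyl]-5,7-dihydroxy-8-methoxy-2H-chromen-2-one | COc1ccc(-c2cc(=O)oc3c(OC)c(O)cc(O)c23)cc1OCc1ccccc1 | intermediate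
15 | 4-[3-(benzyloxy)-4-methoxyphenyl]-5,7,8-trimethoxy-2H-chromen-2-one | COc1ccc(-c2cc(=O)oc3c(OC)c(OC)cc(OC)c23)cc1OCc1ccccc1 | intermediate
16 | 4-(3-hydroxy-4-methoxyphenyl)-5,7,8-trimethoxy-2H-chromen-2-one | COc1ccc(-c2cc(=O)oc3c(OC)c(OC)cc(OC)c23)cc1O | target

**Total step count:** 7
**Longest linear sequence:** 7 steps (1 → 16)

**Steps most likely to fail**

Step 5 (proposed new method). What may go wrong: lactonisation of the inner enolate oxygen onto the C5 ester, or addition of base or methoxide to the pyranone, may outrun deprotonation of the methyl group and C-acylation, so that ring A does not form. The fallback uses known chemistry and brings ring A in intact instead of building it. It sets out from alkynoate 4 and returns to the route at 15. Saponification of 4 (LiOH, THF/H2O) should give 3-[3-(benzyloxy)-4-methoxyphenyl]prop-2-ynoic acid F1. Steglich esterification with 2,3,5-trimethoxyphenol (DCC, DMAP, CH2Cl2) should give 2,3,5-trimethoxyphenyl 3-[3-(benzyloxy)-4-methoxyphenyl]prop-2-ynoate F2. Intramolecular hydroarylation of this aryl alkynoate (Ph3PAuCl/AgOTf, 1,2-dichloroethane) can occur only at the one free ortho carbon of the phenol ring, which is ortho and para to methoxy groups. It should close the lactone ring and give 15, which enters step 7.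

Step 4. What may go wrong: the stabilised dienolate may add too slowly to the Weinreb amide, or the tetrahedral alkoxide may attack the neighbouring C5 ester on warming. The fallback replaces acylation by aldol addition and oxidation. It sets out from 7 and returns at 11. The lithiated pyranone from 7 is treated with acetaldehyde at −78 °C and quenched cold with acetic acid, so that the alkoxide has no time to lactonise. This should give methyl 4-[3-(benzyloxy)-4-methoxyphenyl]-6-(2-hydroxy-1-methoxypropyl)-2-oxo-2H-pyran-5-carboxylate F3 as a diastereomer mixture. Dess–Martin oxidation (CH2Cl2, NaHCO3) should then give 11.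

Step 3. What may go wrong: the Michael adduct may fail to reach the alkene geometry needed for lactonisation, or conjugate addition may go through the enolate oxygen instead of carbon. The fallback attaches the aryl group by cross-coupling to a preformed pyranone. It sets out from 5 and returns at 7. Condensation of 5 with malonyl dichloride (CH2Cl2, reflux) should give methyl 4-hydroxy-6-(methoxymethyl)-2-oxo-2H-pyran-5-carboxylate F4. Triflation (Tf2O, Et3N, CH2Cl2, −78 °C) should give methyl 6-(methoxymethyl)-2-oxo-4-{[(trifluoromethyl)sulfonyl]oxy}-2H-pyran-5-carboxylate F5. Suzuki–Miyaura coupling with [3-(benzyloxy)-4-methoxyphenyl]boronic acid (Pd(PPh3)4, K3PO4, dioxane, 80 °C) should give 7.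

**Further compounds**
F1 | step 5 | 3-[3-(benzyloxy)-4-methoxyphenyl]prop-2-ynoic acid | OC(=O)C#Cc1ccc(OC)c(OCc2ccccc2)c1
F2 | step 5 | 2,3,5-trimethoxyphenyl 3-[3-(benzyloxy)-4-methoxyphenyl]prop-2-ynoate | COc1cc(OC)c(OC)c(OC(=O)C#Cc2ccc(OC)c(OCc3ccccc3)c2)c1
F3 | step 4 | methyl 4-[3-(benzyloxy)-4-methoxyphenyl]-6-(2-hydroxy-1-methoxypropyl)-2-oxo-2H-pyran-5-carboxylate (diastereomer mixture, racemic) | COC(C(C)O)c1oc(=O)cc(-c2ccc(OC)c(OCc3ccccc3)c2)c1C(=O)OC
F4 | step 3 | methyl 4-hydroxy-6-(methoxymethyl)-2-oxo-2H-pyran-5-carboxylate | COCc1oc(=O)cc(O)c1C(=O)OC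
F5 | step 3 | methyl 6-(methoxymethyl)-2-oxo-4-{[(trifluoromethyl)sulfonyl]oxy}-2H-pyran-5-carboxylate | COCc1oc(=O)cc(OS(=O)(=O)C(F)(F)F)c1C(=O)OC
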